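The runs are calculated for an exercise.

If the next flask is to be charged from the three earlier runs, decide first whether more free base or a longer wait would buy anything, and hold every figure to that decision.

all flasks: electrophile 0.20 M (fed, over 12 s)
- red: nucleophile 0.40 M; free base 0.25 M; run made earlier
- amber: nucleophile 0.40 M; free base 0.52 M; run made earlier
- teal: nucleophile 0.40 M; free base 1.1 M; run made earlier
- south: nucleophile 0.400 M; free base 0.480 M; time 4.0 min
- north: nucleophile 0.400 M; free base 0.960 M; time 4.0 min
- east: nucleophile 0.400 M; free base 0.240 M; time 4.0 min

- red (time / s: electrophile / %, product / %): 10.0: 67, 18; 20.0: 51, 47; 30.0: 39, 61; 60.0: 14, 85; 120: 1, 97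
- amber (time / s: electrophile / %, product / %): 10.0: 64, 21; 30.0: 36, 62; 60.0: 13, 88; 80.0: 9, 93; 120: 2, 97
- teal (time / s: electrophile / %, product / %): 10.0: 68, 19; 20.0: 54, 47; 30.0: 31, 65; 60.0: 12, 85; 120: 2, 97

(scatter of a reading: 1.5 percentage points)

- for product the crystals are counted in
- as a solid, counted per litre of solution: crystals
- on the list of suspects stand: crystals <-> product; acid set free -> by-product carried off; electrophile + nucleophile -> acid set free + product; acid set free + free base <-> salt of the base; nucleophile + acid set free <-> protonated nucleophile
- percentages count the whole charge, also what has not yet gone in

- part of the electrophile that has reacted at the end, south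
- part of the electrophile that has reacted at the end, north
- part of the electrophile that has reacted at the end, east
- what raising the concentration of free base from its lowest to its highest value here does to the part of the electrophile that has reacted (changes below 5 percentage points count as none) (no change / it rises / it falls)

1. Reckon 1.00 electrophile charges of spare nucleophile, meaning the nucleophile charged over the electrophile charged, less one, for south, north and east alike. Since the suspect step spends one nucleophile per electrophile, a negative spare leaves that fraction of the electrophile charge as a floor, while a positive spare, so long as free base keeps the acid set free off the nucleophile, makes the electrophile the limiting reagent, free to fall towards nothing, so zero is the crossing at which control changes hands.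

2. Hold the free base against the same charge: east, the leanest, carries 1.20 electrophile charges of it, more than the acid that charge can set free. Note too that the earlier runs, from 0.25 M to 1.1 M of free base, read 1%, 2% and 2% of electrophile at 120 s, a spread of 1 percentage point against a scatter of 1.5 points.

3. Read the tail in the amber run, where the electrophile peak goes from 13% at 60.0 s to 2% at 120 s, and, with the spare positive, carry that fall on at the same fraction per second to 4.0 min, which gives my own reckoning for a flask like amber of about 0.0473% of the charge unreacted, an estimate with the scatter of its inputs in it.

4. Keep east, then, the recipe with less free base than south or north, and add neither base nor time.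

The forecast gives 99.9% for south, 99.9% for north and 99.8% for east, with the trend no change: “Conversion should be essentially complete in all three, so there is no change.”

South, north and east give 99.9%, 99.9% and 99.9%, with the trend no change and a change of 0.046 points.

    crystals ⇌ product, rate k1*(cs1 - [product]) while solid is left; crystals form when [product] > cs1 (solubility = 14.0 mM, k = 2.47 s⁻¹)
    acid set free → by-product carried off (k = 0.0815 s⁻¹)
    electrophile + nucleophile → acid set free + product (k = 0.145 M⁻¹ s⁻¹)
    acid set free + free base ⇌ salt of the base (K = 1040 M⁻¹, k = 10.6 M⁻¹ s⁻¹)
    nucleophile + acid set free ⇌ protonated nucleophile, settled at all times (K = 60.4 M⁻¹)

In north the turnover of electrophile with nucleophile reaches its halfway mark by 0.347 min, far sooner than the reading at 4.0 min, and at 0.347 min the acid set free has a half-life of 0.075 s by its forward rate with free base, far shorter than the 0.80 min of the nucleophile by its step with the electrophile. North ends with 49.3% of its nucleophile free, against 50.0% of its own charge reckoned as spare, while the neighbour like north but with 0.16 M of nucleophile has a spare of −0.200 electrophile charges and keeps 25.3% of its electrophile at 4.00 min, above the floor of 20.0%.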